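**Plan**

- Retrosynthesis: the aryl–CH2 bond of the diarylmethane is cut first (at the ring A carbon lying between the oxygen-bearing and the methyl-bearing carbons). This divides the target into two molecules of one monomer, phenol 12. In 12 the CMe2 carbon is taken back to C=O, the C(aryl)(CH3)–CH2 ring bond is cut by a retro-1,2-shift to the vinylcyclobutanol 7, and the aryl–alkenyl bond leads to bromocreosol and 1-ethynylcyclobutan-1-ol.
- Forward: both arenes come ready-made from creosol. The aryl–alkenyl bond is made in step 3, the cyclopentane by four-to-five ring enlargement in step 5, and C=O becomes CMe2 in steps 6–8. One portion of 12 is then oxidised at its ring methyl and united with a second portion (steps 9–10), and the ethers are cleaved (step 11).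
- The two cyclopentanes of the target are the same ring of 12, so step 5 is the only ring closure of the skeleton and no skeletal ring is closed after it.
- Enabling feature: the phenolic O–H on the aromatic carbon next to the one that carries the cyclopentane. It lets the α-substituted styrene be protonated to an ortho-quinone methide whose exocyclic carbon is the future quaternary centre, and it gives the chiral acid a second anchoring point. The neighbouring ring carbon (future CMe2) is the cyclobutanol carbinol carbon and emerges as the ketone.
- Stereochemistry: both (S) quaternary centres come from the single catalyst-controlled 1,2-shift, which gives the (R)-ketone 9; the descriptor changes only by priority when C=O becomes CMe2. The centre is non-enolisable, and no later step creates a cation, radical or anion at or next to it.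
- The same O–H is para to the ring methyl and later permits its oxidation via a para-quinone methide. The bulky cyclopentyl shields the other free ring position, so the union should occur between OCH3 and CH3.

Key step: step 5

Assumption: the sense of induction of the chiral acid cannot be predicted with certainty. The route is written for whichever enantiomer of the catalyst a test run shows to be the one leading to the (R)-ketone 9.

**Step 1**
Reactants: 1 2-methoxy-4-methylphenol (creosol)
Product: 2 2-bromo-6-methoxy-4-methylphenol
Conditions: Br2 (1.0 equiv), CH2Cl2, 0 °C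
Reagents that add atoms: bromine (BrBr)
Why: Electrophilic aromatic bromination; the free hydroxyl is the strongest director and its para position is blocked by the methyl, so bromine should enter the free ortho position.

**Step 2**
Reactants: 2 2-bromo-6-methoxy-4-methylphenol
Product: 3 (2-bromo-6-methoxy-4-methylphenoxy)(tert-butyl)dimethylsilane
Conditions: TBSCl, imidazole, DMF, rt
Reagents that add atoms: tert-butyldimethylsilyl chloride (CC(C)(C)[Si](C)(C)Cl)
Why: Standard phenol silylation; the silyl ether masks the acidic O–H for the Grignard step and can later be removed by fluoride without acid, which would trigger the rearrangement prematurely.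

**Step 3**
Reactants: 3 (2-bromo-6-methoxy-4-methylphenoxy)(tert-butyl)dimethylsilane; 4 1-ethynylcyclobutan-1-ol
Product: 6 1-{1-[2-(tert-butyldimethylsilyloxy)-3-methoxy-5-methylphenyl]ethenyl}cyclobutan-1-ol, via arylmagnesium bromide 5 (not isolated)
Conditions: 3 (3 equiv), Mg, THF, 40 °C; then 4 (1 equiv), CuI (10 mol%), THF, 0 → 60 °C; aq NH4Cl
Reagents that add atoms: none
Why: Magnesium insertion followed by copper-catalysed anti-carbomagnesiation of the propargylic alkoxide; the aryl group is delivered to the alkyne carbon next to the carbinol while magnesium sits on the terminal carbon in a five-membered alkoxide chelate, so protonolysis should give the 1,1-disubstituted alkene.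

**Step 4**
Reactants: 6 1-{1-[2-(tert-butyldimethylsilyloxy)-3-methoxy-5-methylphenyl]ethenyl}cyclobutan-1-ol
Product: 7 2-[1-(1-hydroxycyclobutyl)ethenyl]-6-methoxy-4-methylphenol
Conditions: TBAF (1.1 equiv), THF, 0 °C; neutral aqueous work-up
Reagents that add atoms: none
Why: Fluoride cleavage of the aryl silyl ether under basic, acid-free conditions that should leave the acid-sensitive tertiary allylic cyclobutanol untouched.

**Step 5**
Reactants: 7 2-[1-(1-hydroxycyclobutyl)ethenyl]-6-methoxy-4-methylphenol
Product: 9 (2R)-2-(2-hydroxy-3-methoxy-5-methylphenyl)-2-methylcyclopentan-1-one, via ortho-quinone methide 8 (not isolated)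
Conditions: 3,3'-bis(2,4,6-triisopropylphenyl)-1,1'-binaphthyl-2,2'-diyl N-triflylphosphoramide (5 mol%, using the enantiomer that gives 9), toluene (0.02 M), −40 → −20 °C
Reagents that add atoms: none
Why: Proposed new method: the chiral acid should protonate the terminal CH2 of the styrene, the ortho hydroxyl turning the benzylic carbon into the exocyclic carbon of ortho-quinone methide 8 (a 2-hydroxybenzylic cation paired with the chiral anion); a cyclobutane C–C bond then migrates to this carbon while the carbinol O–H proton returns to the anion, releasing the four-ring strain and forming the C=O (semipinacol rearrangement). The closest known reaction types are the chiral phosphoric acid-catalysed protonation/semipinacol ring expansion of cyclobutanols bearing an enol ether, the enantioselective protio-semipinacol rearrangement of vinyl cyclopropanols under hydrogen-bond-donor/HCl co-catalysis, chiral Brønsted acid-catalysed additions to ortho-quinone methides, and the protio-semipinacol rearrangement of 1-(1-arylvinyl)cyclobutanols with achiral acids. The cyclopentanone ring is closed by ring enlargement, a suprafacial 1,2-shift of a ring CH2 from the carbinol carbon to the adjacent cationic carbon (four- to five-membered), not by an exo or endo cyclisation. The new quaternary stereocentre is set by the catalyst: the anion is held by two hydrogen bonds, to the phenolic O–H of the quinone methide and to the cyclobutanol O–H, which fixes the geometry about the exocyclic bond and leaves one face of the planar benzylic carbon open to the migrating bond; since the two ring CH2 groups of the cyclobutanol are equivalent, facial selection alone decides the configuration. The step needs enantioface selectivity and chemoselectivity for the intramolecular shift over dimerisation of 8 or ionisation of the tertiary hydroxyl; the substrate secures the latter through strain release and the proximity of the migrating bond, supported by dilution and low temperature. The centre formed is quaternary and non-enolisable, so it cannot be eroded afterwards.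

**Step 6**
Reactants: 9 (2R)-2-(2-hydroxy-3-methoxy-5-methylphenyl)-2-methylcyclopentan-1-one
Product: 10 2-methoxy-4-methyl-6-[(1S)-1-methyl-2-methylidenecyclopentyl]phenol
Conditions: Ph3PCH3Br, KOtBu (3.5 equiv each), toluene, 90 °C
Reagents that add atoms: methyltriphenylphosphonium bromide (C[P+](c1ccccc1)(c1ccccc1)c1ccccc1.[Br-])
Why: Wittig methylenation with excess ylide (one equivalent is consumed by the phenol); the reaction type is established for 2-aryl-2-methylcyclopentanones and the α-quaternary centre cannot epimerise.

**Step 7**
Reactants: 10 2-methoxy-4-methyl-6-[(1S)-1-methyl-2-methylidenecyclopentyl]phenol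
Product: 11 2-methoxy-4-methyl-6-[(4S)-4-methylspiro[2.4]heptan-4-yl]phenol
Conditions: Et2Zn (3 equiv), CH2I2 (6 equiv), CH2Cl2, 0 °C → rt
Reagents that add atoms: diiodomethane (ICI)
Why: Simmons–Smith cyclopropanation in the Furukawa variant; the zinc phenoxide formed in the flask carries the carbenoid and should deliver it to the nearby hindered exocyclic alkene.

**Step 8**
Reactants: 11 2-methoxy-4-methyl-6-[(4S)-4-methylspiro[2.4]heptan-4-yl]phenol
Product: 12 2-methoxy-4-methyl-6-[(1S)-1,2,2-trimethylcyclopentyl]phenol
Conditions: H2 (4 atm), PtO2, AcOH, rt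
Reagents that add atoms: none
Why: Catalytic hydrogenolysis of the spirocyclopropane at its least substituted bond (CH2–CH2) should turn the spiro carbon into CMe2, the classical way to a gem-dimethyl group beside a quaternary carbon, with no cationic intermediate near the stereocentre.

**Step 9**
Reactants: 12 2-methoxy-4-methyl-6-[(1S)-1,2,2-trimethylcyclopentyl]phenol
Product: 14 2-methoxy-4-(methoxymethyl)-6-[(1S)-1,2,2-trimethylcyclopentyl]phenol, via para-quinone methide 13 (not isolated)
Conditions: DDQ (1.05 equiv), MeOH, 0 °C → rt
Reagents that add atoms: methanol (CO)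
Why: DDQ oxidation of a 2,6-disubstituted 4-methylphenol to its para-quinone methide followed by 1,6-addition of methanol; the hydroxyl para to the methyl makes the benzylic oxidation selective and one equivalent of oxidant should stop it at the ether.

**Step 10**
Reactants: 14 2-methoxy-4-(methoxymethyl)-6-[(1S)-1,2,2-trimethylcyclopentyl]phenol; 12 2-methoxy-4-methyl-6-[(1S)-1,2,2-trimethylcyclopentyl]phenol
Product: 16 3-{[4-hydroxy-3-methoxy-5-[(1S)-1,2,2-trimethylcyclopentyl]phenyl]methyl}-2-methoxy-4-methyl-6-[(1S)-1,2,2-trimethylcyclopentyl]phenol, via 4-hydroxybenzyl cation 15 (not isolated)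
Conditions: 12 (4 equiv, excess recovered), TsOH·H2O (5 mol%), (CF3)2CHOH/CH2Cl2, 0 °C → rt, slow addition of 14
Reagents that add atoms: none
Why: Acid-catalysed Friedel–Crafts benzylation; the ether oxygen of 14 is protonated and methanol leaves to give the 4-hydroxybenzyl cation 15, stabilised by the para hydroxyl and the ionising solvent, which should be attacked by the excess of 12 at its only unhindered open ring carbon (between OCH3 and CH3; the other open position is shielded by the adjacent quaternary cyclopentyl), O-alkylation being reversible under acid.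

**Step 11**
Reactants: 16 3-{[4-hydroxy-3-methoxy-5-[(1S)-1,2,2-trimethylcyclopentyl]phenyl]methyl}-2-methoxy-4-methyl-6-[(1S)-1,2,2-trimethylcyclopentyl]phenol
Product: 17 3-{[3,4-dihydroxy-5-[(1S)-1,2,2-trimethylcyclopentyl]phenyl]methyl}-4-methyl-6-[(1S)-1,2,2-trimethylcyclopentyl]benzene-1,2-diol (CNP0137546.1)
Conditions: BBr3, CH2Cl2, −78 °C → rt; degassed H2O work-up under argon
Reagents that add atoms: none
Why: Lewis acid cleavage of the two aryl methyl ethers (BBr3 demethylation), each ortho to a free hydroxyl, which should not affect the diarylmethane or the quaternary centres.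

**Compound list**

1 | 2-methoxy-4-methylphenol (creosol) | Cc1ccc(O)c(OC)c1 | starting material
2 | 2-bromo-6-methoxy-4-methylphenol | Cc1cc(Br)c(O)c(OC)c1 | intermediate
3 | (2-bromo-6-methoxy-4-methylphenoxy)(tert-butyl)dimethylsilane | Cc1cc(Br)c(O[Si](C)(C)C(C)(C)C)c(OC)c1 | intermediate
4 | 1-ethynylcyclobutan-1-ol | C#CC1(O)CCC1 | starting material
5 | [2-(tert-butyldimethylsilyloxy)-3-methoxy-5-methylphenyl]magnesium bromide | Cc1cc([Mg]Br)c(O[Si](C)(C)C(C)(C)C)c(OC)c1 | intermediate
6 | 1-{1-[2-(tert-butyldimethylsilyloxy)-3-methoxy-5-methylphenyl]ethenyl}cyclobutan-1-ol | C=C(c1cc(C)cc(OC)c1O[Si](C)(C)C(C)(C)C)C1(O)CCC1 | intermediate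
7 | 2-[1-(1-hydroxycyclobutyl)ethenyl]-6-methoxy-4-methylphenol | C=C(c1cc(C)cc(OC)c1O)C1(O)CCC1 | intermediate
8 | 6-[1-(1-hydroxycyclobutyl)ethylidene]-2-methoxy-4-methylcyclohexa-2,4-dien-1-one (ortho-quinone methide, bound to the acid) | CC(=C1C=C(C)C=C(OC)C1=O)C1(O)CCC1 | intermediate
9 | (2R)-2-(2-hydroxy-3-methoxy-5-methylphenyl)-2-methylcyclopentan-1-one | Cc1cc([C@@]2(C)CCCC2=O)c(O)c(OC)c1 | intermediate
10 | 2-methoxy-4-methyl-6-[(1S)-1-methyl-2-methylidenecyclopentyl]phenol | Cc1cc([C@@]2(C)CCCC2=C)c(O)c(OC)c1 | intermediate
11 | 2-methoxy-4-methyl-6-[(4S)-4-methylspiro[2.4]heptan-4-yl]phenol | Cc1cc([C@@]2(C)CCCC23CC3)c(O)c(OC)c1 | intermediate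
12 | 2-methoxy-4-methyl-6-[(1S)-1,2,2-trimethylcyclopentyl]phenol | Cc1cc([C@@]2(C)CCCC2(C)C)c(O)c(OC)c1 | intermediate
13 | 2-methoxy-4-methylidene-6-[(1S)-1,2,2-trimethylcyclopentyl]cyclohexa-2,5-dien-1-one (para-quinone methide) | C=C1C=C(OC)C(=O)C([C@@]2(C)CCCC2(C)C)=C1 | intermediate
14 | 2-methoxy-4-(methoxymethyl)-6-[(1S)-1,2,2-trimethylcyclopentyl]phenol | COCc1cc(OC)c(O)c([C@@]2(C)CCCC2(C)C)c1 | intermediate
15 | {4-hydroxy-3-methoxy-5-[(1S)-1,2,2-trimethylcyclopentyl]phenyl}methylium (4-hydroxybenzyl cation, paired with tosylate) | [CH2+]c1cc(OC)c(O)c([C@@]2(C)CCCC2(C)C)c1 | intermediate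
16 | 3-{[4-hydroxy-3-methoxy-5-[(1S)-1,2,2-trimethylcyclopentyl]phenyl]methyl}-2-methoxy-4-methyl-6-[(1S)-1,2,2-trimethylcyclopentyl]phenol | Cc1cc([C@@]2(C)CCCC2(C)C)c(O)c(OC)c1Cc1cc(OC)c(O)c([C@@]2(C)CCCC2(C)C)c1 | intermediate
17 | 3-{[3,4-dihydroxy-5-[(1S)-1,2,2-trimethylcyclopentyl]phenyl]methyl}-4-methyl-6-[(1S)-1,2,2-trimethylcyclopentyl]benzene-1,2-diol | Cc1cc([C@@]2(C)CCCC2(C)C)c(O)c(O)c1Cc1cc(O)c(O)c([C@@]2(C)CCCC2(C)C)c1 | target

**Totals**

Total step count: 11. Longest linear sequence: 11 steps (1 → 17; 12 enters step 10 a second time as the nucleophile).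

**Steps most likely to fail**

Step 5 (proposed new method). What may go wrong: insufficient facial discrimination by the chiral acid, or diversion of the quinone methide into intermolecular dimerisation or loss of the tertiary hydroxyl. The fallback sets out from 7 and comes back at 9, using resolution in place of asymmetric catalysis. The rearrangement is run with an achiral acid (diphenyl phosphate, 10 mol%, toluene, rt), a known reaction type for 1-(1-arylvinyl)cyclobutanols, and should give the racemic ketone F1. Acylation of the phenol with (1R,2S,5R)-menthyl chloroformate (Et3N, DMAP, CH2Cl2) should give the diastereomeric menthyl carbonate of the (R)-ketone F2 and menthyl carbonate of the (S)-ketone F3, to be separated by crystallisation or chromatography. Hydrolysis of F2 (LiOH, THF/H2O) returns 9.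

Step 10. What may go wrong: self-condensation of the benzylic electrophile and further alkylation of the product at its open ring B position, giving oligomers instead of the cross-coupled diarylmethane. The fallback sets out from 12 and comes back at 17, using a polar addition of an aryllithium to an aldehyde. O-Methylation of 12 (MeI, K2CO3, acetone) should give the dimethyl ether F4, and bromination (NBS, MeCN) at the open position between OCH3 and CH3 the aryl bromide F5. A second portion of 12 is oxidised with DDQ (2.2 equiv, aqueous dioxane) to the hydroxy aldehyde F7 and O-methylated to the dimethoxy aldehyde F8. Bromine–lithium exchange on F5 (n-BuLi, THF, −78 °C) gives the aryllithium F6, which adds to F8 to give the diarylmethanol F9. Ionic hydrogenation (Et3SiH, CF3CO2H, CH2Cl2) should give the tetramethyl ether F10, and BBr3 as in step 11 then gives 17.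

Step 3. What may go wrong: slow arylmagnesiation by the ortho-substituted Grignard reagent at the hindered tertiary propargylic alkoxide, with competing deprotonation of the alkyne C–H. The fallback sets out from 2 and 4 and comes back at 7, using a cross-coupling that also makes the silyl protection unnecessary. Copper-catalysed internal-selective hydroboration of 4 (CuCl, 1,3-dimesitylimidazolinium chloride, NaOtBu, B2pin2, MeOH, THF) should give the alkenylboronate F11. Suzuki–Miyaura coupling of F11 with unprotected 2 (PdCl2(dppf), K3PO4, dioxane/H2O, 80 °C) should give 7 directly.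

**Further compounds**

F1 | step 5 | racemic 2-(2-hydroxy-3-methoxy-5-methylphenyl)-2-methylcyclopentan-1-one | Cc1cc(C2(C)CCCC2=O)c(O)c(OC)c1
F2 | step 5 | (1R,2S,5R)-5-methyl-2-(propan-2-yl)cyclohexyl 2-methoxy-4-methyl-6-[(1R)-1-methyl-2-oxocyclopentyl]phenyl carbonate | CC(C)[C@@H]1CC[C@@H](C)C[C@H]1OC(=O)Oc1c(OC)cc(C)cc1[C@@]2(C)CCCC2=O
F3 | step 5 | (1R,2S,5R)-5-methyl-2-(propan-2-yl)cyclohexyl 2-methoxy-4-methyl-6-[(1S)-1-methyl-2-oxocyclopentyl]phenyl carbonate | CC(C)[C@@H]1CC[C@@H](C)C[C@H]1OC(=O)Oc1c(OC)cc(C)cc1[C@]2(C)CCCC2=O
F4 | step 10 | 1,2-dimethoxy-5-methyl-3-[(1S)-1,2,2-trimethylcyclopentyl]benzene | Cc1cc([C@@]2(C)CCCC2(C)C)c(OC)c(OC)c1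
F5 | step 10 | 2-bromo-3,4-dimethoxy-1-methyl-5-[(1S)-1,2,2-trimethylcyclopentyl]benzene | Cc1cc([C@@]2(C)CCCC2(C)C)c(OC)c(OC)c1Br
F6 | step 10 | {2,3-dimethoxy-6-methyl-4-[(1S)-1,2,2-trimethylcyclopentyl]phenyl}lithium | Cc1cc([C@@]2(C)CCCC2(C)C)c(OC)c(OC)c1[Li]
F7 | step 10 | 4-hydroxy-3-methoxy-5-[(1S)-1,2,2-trimethylcyclopentyl]benzaldehyde | O=Cc1cc(OC)c(O)c([C@@]2(C)CCCC2(C)C)c1
F8 | step 10 | 3,4-dimethoxy-5-[(1S)-1,2,2-trimethylcyclopentyl]benzaldehyde | O=Cc1cc(OC)c(OC)c([C@@]2(C)CCCC2(C)C)c1
F9 | step 10 | {3,4-dimethoxy-5-[(1S)-1,2,2-trimethylcyclopentyl]phenyl}{2,3-dimethoxy-6-methyl-4-[(1S)-1,2,2-trimethylcyclopentyl]phenyl}methanol (mixture at the carbinol carbon) | Cc1cc([C@@]2(C)CCCC2(C)C)c(OC)c(OC)c1C(O)c1cc(OC)c(OC)c([C@@]2(C)CCCC2(C)C)c1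
F10 | step 10 | 1-{[3,4-dimethoxy-5-[(1S)-1,2,2-trimethylcyclopentyl]phenyl]methyl}-2,3-dimethoxy-6-methyl-4-[(1S)-1,2,2-trimethylcyclopentyl]benzene | Cc1cc([C@@]2(C)CCCC2(C)C)c(OC)c(OC)c1Cc1cc(OC)c(OC)c([C@@]2(C)CCCC2(C)C)c1
F11 | step 3 | 1-[1-(4,4,5,5-tetramethyl-1,3,2-dioxaborolan-2-yl)ethenyl]cyclobutan-1-ol | C=C(B1OC(C)(C)C(C)(C)O1)C1(O)CCC1
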